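**Retrosynthetic overview**

- The target is opened in one operation to an acyclic 2‑furylmethyl ketone carrying a (Z)‑2‑(bromomethyl)enoate. Furan oxidation unveils the (Z)‑4‑oxo‑enal and the 1,3‑dione.
- Ring order, all in the last step: 3(2H)‑furanone by O10→C3 hemiketalisation and loss of water, then the ten‑membered carbocycle by an indium Barbier closure of C6–C7 (the bond the germacrene cyclase makes), then the 12,6‑lactone from the new alkoxide.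
- The acyclic bromide comes from an α‑acyloxy aldehyde and methyl propiolate (vinylalane addition, SN2′ bromination); the ester comes from methacrylic anhydride.
- The aldehyde comes from a furfuryl stannane (from methyl 2‑methylfuran‑3‑carboxylate) and a silyloxy γ‑lactone, joined at C1–C2 by lactone opening.
- The lactone comes from methyl pyruvate and the enol silane of 1,1‑dimethoxyacetone: a Cu[(R,R)‑tBu‑box](OTf)2 Mukaiyama aldol sets C10 and a CBS reduction sets C8.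

Assumption: positions are cited in germacrane numbering (C1 ketone, C3 enol‑ether carbon, C4=C5, C6 and C7 lactone carbons, C8 ester carbon, C10 quaternary carbon, C11=C13, C12 lactone carbonyl, C15 hydroxymethyl); the given SMILES is read as (4Z,6R,7R,8R,10R).

**Route**

Step 1
Reactants: 1 methyl 2‑methylfuran‑3‑carboxylate
Product: 2 methyl 2‑[(tributylstannyl)methyl]furan‑3‑carboxylate
Conditions: LiN(iPr)2, THF, −78 °C; Bu3SnCl, −78 → 0 °C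
Reagents that add atoms: tributyltin chloride CCCC[Sn](Cl)(CCCC)CCCC
Why: Lateral metalation of the 2‑methyl group (vinylogous ester enolate, as for the dianion of the parent acid) followed by C‑stannylation, which restores the furan; no stereocentre.

Step 2
Reactants: 2 methyl 2‑[(tributylstannyl)methyl]furan‑3‑carboxylate
Product: 3 {2‑[(tributylstannyl)methyl]furan‑3‑yl}methanol
Conditions: LiAlH4, Et2O, 0 °C
Reagents that add atoms: none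
Why: Hydride reduction of the ester to the primary alcohol (future C15–OH); the C–Sn bond is inert to LiAlH4.

Step 3
Reactants: 3 {2‑[(tributylstannyl)methyl]furan‑3‑yl}methanol
Product: 4 tert‑butyl(dimethyl)({2‑[(tributylstannyl)methyl]furan‑3‑yl}methoxy)silane
Conditions: TBSCl, imidazole, DMF, rt
Reagents that add atoms: tert‑butyldimethylsilyl chloride CC(C)(C)[Si](C)(C)Cl
Why: Standard silyl ether protection of the primary alcohol so that it survives the organolithium, acylation and bromination steps.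

Step 4
Reactants: 5 1,1‑dimethoxypropan‑2‑one
Product: 6 [(3,3‑dimethoxyprop‑1‑en‑2‑yl)oxy](triethyl)silane
Conditions: LiN(iPr)2, THF, −78 °C; Et3SiCl
Reagents that add atoms: chlorotriethylsilane CC[Si](Cl)(CC)CC
Why: Kinetic enolate formation at the methyl group and O‑silylation (enol silane synthesis); the hindered acetal C–H is not removed at −78 °C.

Step 5
Reactants: 6 [(3,3‑dimethoxyprop‑1‑en‑2‑yl)oxy](triethyl)silane; 7 methyl 2‑oxopropanoate (methyl pyruvate)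
Product: 8 methyl (2R)‑5,5‑dimethoxy‑2‑methyl‑4‑oxo‑2‑[(triethylsilyl)oxy]pentanoate
Conditions: Cu[(R,R)‑tBu‑box](OTf)2 (10 mol %), CH2Cl2, −78 °C (tBu‑box = 2,2′‑(propane‑2,2‑diyl)bis[4‑tert‑butyl‑4,5‑dihydro‑1,3‑oxazole])
Reagents that add atoms: none
Why: Evans Mukaiyama aldol: pyruvate chelates copper and the (R,R)‑ligand leaves the re face of the ketone open (mirror image of the (S,S)‑catalyst, which gives si‑face addition), so the quaternary carbinol C10 is formed R with silyl transfer to its oxygen.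

Step 6
Reactants: 8 methyl (2R)‑5,5‑dimethoxy‑2‑methyl‑4‑oxo‑2‑[(triethylsilyl)oxy]pentanoate
Product: 10 (3R,5R)‑5‑(dimethoxymethyl)‑3‑methyl‑3‑[(triethylsilyl)oxy]oxolan‑2‑one, via hydroxy ester 9 (not isolated)
Conditions: Me‑CBS oxazaborolidine (20 mol %, used as whichever enantiomer delivers (2R,4R)‑9), BH3·SMe2, THF, −30 °C; MeOH; then PPTS (cat.), PhMe, 50 °C
Reagents that add atoms: none
Why: Corey–Bakshi–Shibata reduction in which the dimethoxymethyl group is taken as the large ketone substituent (as in CBS reductions of α‑keto acetals), and the chosen oxazaborolidine enantiomer gives the (R)‑carbinol C8 under catalyst control; the γ‑hydroxy ester then lactonises under mild acid.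

Step 7
Reactants: 4 tert‑butyl(dimethyl)({2‑[(tributylstannyl)methyl]furan‑3‑yl}methoxy)silane; 10 (3R,5R)‑5‑(dimethoxymethyl)‑3‑methyl‑3‑[(triethylsilyl)oxy]oxolan‑2‑one
Product: 12 (3R,5R)‑1‑[3‑({[tert‑butyl(dimethyl)silyl]oxy}methyl)furan‑2‑yl]‑5‑hydroxy‑6,6‑dimethoxy‑3‑methyl‑3‑[(triethylsilyl)oxy]hexan‑2‑one, via furfuryllithium 11 (not isolated)
Conditions: n‑BuLi, THF, −78 °C; then 10, −78 °C; H2O
Reagents that add atoms: n‑butyllithium [Li]CCCC (lithium kept only in 11)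
Why: Tin–lithium exchange gives the resonance‑stabilised furfuryllithium, which adds once to the lactone carbonyl (the cyclic lithium hemiketal resists a second addition) and so forms the C1–C2 bond and frees the C8 hydroxyl; 12 equilibrates with its cyclic hemiketal and no stereocentre is touched.

Step 8
Reactants: 12 (3R,5R)‑1‑[3‑({[tert‑butyl(dimethyl)silyl]oxy}methyl)furan‑2‑yl]‑5‑hydroxy‑6,6‑dimethoxy‑3‑methyl‑3‑[(triethylsilyl)oxy]hexan‑2‑one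
Product: 13 (2R,4R)‑6‑[3‑({[tert‑butyl(dimethyl)silyl]oxy}methyl)furan‑2‑yl]‑1,1‑dimethoxy‑4‑methyl‑5‑oxo‑4‑[(triethylsilyl)oxy]hexan‑2‑yl 2‑methylprop‑2‑enoate
Conditions: methacrylic anhydride, Et3N, DMAP (cat.), CH2Cl2, 0 °C → rt
Reagents that add atoms: methacrylic anhydride CC(=C)C(=O)OC(=O)C(C)=C
Why: DMAP‑catalysed acylation of the secondary C8 alcohol of the open‑chain tautomer, which drains the hemiketal equilibrium; the tertiary oxygen is silylated and cannot compete.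

Step 9
Reactants: 13 (2R,4R)‑6‑[3‑({[tert‑butyl(dimethyl)silyl]oxy}methyl)furan‑2‑yl]‑1,1‑dimethoxy‑4‑methyl‑5‑oxo‑4‑[(triethylsilyl)oxy]hexan‑2‑yl 2‑methylprop‑2‑enoate
Product: 14 (2R,4R)‑6‑[3‑({[tert‑butyl(dimethyl)silyl]oxy}methyl)furan‑2‑yl]‑4‑methyl‑1,5‑dioxo‑4‑[(triethylsilyl)oxy]hexan‑2‑yl 2‑methylprop‑2‑enoate
Conditions: Et3SiOTf, 2,6‑lutidine, CH2Cl2, −40 → 0 °C; then H2O
Reagents that add atoms: water O
Why: Fujioka‑type acetal cleavage through a pyridinium intermediate under non‑acidic conditions, so the furan, both silyl ethers and the epimerisable α‑acyloxy centre C8 survive.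

Step 10
Reactants: 14 (2R,4R)‑6‑[3‑({[tert‑butyl(dimethyl)silyl]oxy}methyl)furan‑2‑yl]‑4‑methyl‑1,5‑dioxo‑4‑[(triethylsilyl)oxy]hexan‑2‑yl 2‑methylprop‑2‑enoate; 15 methyl prop‑2‑ynoate (methyl propiolate)
Product: 17 methyl (3RS,4R,6R)‑8‑[3‑({[tert‑butyl(dimethyl)silyl]oxy}methyl)furan‑2‑yl]‑3‑hydroxy‑6‑methyl‑2‑methylidene‑4‑[(2‑methylprop‑2‑enoyl)oxy]‑7‑oxo‑6‑[(triethylsilyl)oxy]octanoate, via vinylalane 16 (not isolated)
Conditions: iBu2AlH, NMO, THF, 0 °C (15 → 16); then 14, 0 °C → rt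
Reagents that add atoms: diisobutylaluminium hydride CC(C)C[AlH]CC(C)C (aluminium and isobutyl groups kept only in 16)
Why: Hydroalumination of the propiolate gives the α‑alumino acrylate, which adds to the aldehyde faster than to the hindered ketone (amine‑free Morita–Baylis–Hillman‑type vinylalumination), so C8 is not epimerised; the new C7 carbinol is a mixture that is erased in step 11.

Step 11
Reactants: 17 methyl (3RS,4R,6R)‑8‑[3‑({[tert‑butyl(dimethyl)silyl]oxy}methyl)furan‑2‑yl]‑3‑hydroxy‑6‑methyl‑2‑methylidene‑4‑[(2‑methylprop‑2‑enoyl)oxy]‑7‑oxo‑6‑[(triethylsilyl)oxy]octanoate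
Product: 19 methyl (2Z,4R,6R)‑2‑(bromomethyl)‑8‑[3‑({[tert‑butyl(dimethyl)silyl]oxy}methyl)furan‑2‑yl]‑6‑methyl‑4‑[(2‑methylprop‑2‑enoyl)oxy]‑7‑oxo‑6‑[(triethylsilyl)oxy]oct‑2‑enoate, via allylic mesylate 18 (not isolated)
Conditions: MsCl, Et3N, CH2Cl2, −20 °C; then LiBr, THF, rt
Reagents that add atoms: methanesulfonyl chloride CS(=O)(=O)Cl (kept only in 18); lithium bromide [Li+].[Br-]
Why: Mesylation and SN2′ displacement by bromide, the standard conversion of such adducts into (Z)‑2‑(bromomethyl)alk‑2‑enoates; the conjugated Z isomer is the thermodynamic product.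

Step 12
Reactants: 19 methyl (2Z,4R,6R)‑2‑(bromomethyl)‑8‑[3‑({[tert‑butyl(dimethyl)silyl]oxy}methyl)furan‑2‑yl]‑6‑methyl‑4‑[(2‑methylprop‑2‑enoyl)oxy]‑7‑oxo‑6‑[(triethylsilyl)oxy]oct‑2‑enoate
Product: 20 methyl (2Z,4R,6R)‑2‑(bromomethyl)‑6‑hydroxy‑8‑[3‑(hydroxymethyl)furan‑2‑yl]‑6‑methyl‑4‑[(2‑methylprop‑2‑enoyl)oxy]‑7‑oxooct‑2‑enoate
Conditions: HF·pyridine, THF, 0 °C → rt
Reagents that add atoms: none
Why: Fluoride‑driven cleavage of both silyl ethers under mildly acidic conditions that the allylic bromide, the esters and the furan tolerate; it frees the 10‑hydroxyl needed to trap the C3 ketone in step 13.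

Step 13
Reactants: 20 methyl (2Z,4R,6R)‑2‑(bromomethyl)‑6‑hydroxy‑8‑[3‑(hydroxymethyl)furan‑2‑yl]‑6‑methyl‑4‑[(2‑methylprop‑2‑enoyl)oxy]‑7‑oxooct‑2‑enoate
Product: 25 (4Z,6R,7R,8R,10R)‑3,10‑epoxy‑15‑hydroxy‑8‑[(2‑methylprop‑2‑enoyl)oxy]‑1‑oxogermacra‑2,4,11(13)‑trien‑12,6‑olide (the target), via keto‑enal 21 (not isolated), via hemiketal 22 (not isolated), via furanone enal 23 (not isolated), via seco hydroxy ester 24 (not isolated)
Conditions: DMDO, acetone, −78 → −20 °C; PPTS (cat.), CH2Cl2, 0 °C; then In powder, THF/sat. aq. NH4Cl (2 mM), rt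
Reagents that add atoms: dimethyldioxirane CC1(C)OO1
Why: Proposed new method: DMDO epoxidises the more substituted furan bond and the epoxide opens to the (Z)‑4‑oxo‑enal 21 (known furan to cis‑enedione oxidation, which fixes the 4Z geometry); the 10‑hydroxyl adds to the new C3 ketone and acid removes water to give the 3(2H)‑furanone 23 (classical cyclodehydration of α′‑hydroxy‑1,3‑diketones); indium then turns the allylic bromide into an allylindium that adds only to the aldehyde through a chair transition state, closing C6–C7 of the ten‑membered ring (macrocyclising Barbier reaction) and expected to give the trans‑fused (6R,7R) arrangement with the C8 ester pseudo‑equatorial, before the alkoxide lactonises onto the methyl ester; the three operations are individually known and are telescoped here.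

**Compound list**

1 | methyl 2‑methylfuran‑3‑carboxylate | COC(=O)c1ccoc1C | starting material
2 | methyl 2‑[(tributylstannyl)methyl]furan‑3‑carboxylate | COC(=O)c1ccoc1C[Sn](CCCC)(CCCC)CCCC | intermediate
3 | {2‑[(tributylstannyl)methyl]furan‑3‑yl}methanol | OCc1ccoc1C[Sn](CCCC)(CCCC)CCCC | intermediate
4 | tert‑butyl(dimethyl)({2‑[(tributylstannyl)methyl]furan‑3‑yl}methoxy)silane | CC(C)(C)[Si](C)(C)OCc1ccoc1C[Sn](CCCC)(CCCC)CCCC | intermediate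
5 | 1,1‑dimethoxypropan‑2‑one | CC(=O)C(OC)OC | starting material
6 | [(3,3‑dimethoxyprop‑1‑en‑2‑yl)oxy](triethyl)silane | C=C(O[Si](CC)(CC)CC)C(OC)OC | intermediate
7 | methyl 2‑oxopropanoate (methyl pyruvate) | CC(=O)C(=O)OC | starting material
8 | methyl (2R)‑5,5‑dimethoxy‑2‑methyl‑4‑oxo‑2‑[(triethylsilyl)oxy]pentanoate | COC(=O)[C@](C)(O[Si](CC)(CC)CC)CC(=O)C(OC)OC | intermediate
9 | methyl (2R,4R)‑4‑hydroxy‑5,5‑dimethoxy‑2‑methyl‑2‑[(triethylsilyl)oxy]pentanoate | COC(=O)[C@](C)(O[Si](CC)(CC)CC)C[C@@H](O)C(OC)OC | intermediate (not isolated)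
10 | (3R,5R)‑5‑(dimethoxymethyl)‑3‑methyl‑3‑[(triethylsilyl)oxy]oxolan‑2‑one | C[C@@]1(O[Si](CC)(CC)CC)C[C@H](C(OC)OC)OC1=O | intermediate
11 | {[3‑({[tert‑butyl(dimethyl)silyl]oxy}methyl)furan‑2‑yl]methyl}lithium | [Li]Cc1occc1CO[Si](C)(C)C(C)(C)C | intermediate (not isolated)
12 | (3R,5R)‑1‑[3‑({[tert‑butyl(dimethyl)silyl]oxy}methyl)furan‑2‑yl]‑5‑hydroxy‑6,6‑dimethoxy‑3‑methyl‑3‑[(triethylsilyl)oxy]hexan‑2‑one | CC(C)(C)[Si](C)(C)OCc1ccoc1CC(=O)[C@](C)(O[Si](CC)(CC)CC)C[C@@H](O)C(OC)OC | intermediate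
13 | (2R,4R)‑6‑[3‑({[tert‑butyl(dimethyl)silyl]oxy}methyl)furan‑2‑yl]‑1,1‑dimethoxy‑4‑methyl‑5‑oxo‑4‑[(triethylsilyl)oxy]hexan‑2‑yl 2‑methylprop‑2‑enoate | CC(C)(C)[Si](C)(C)OCc1ccoc1CC(=O)[C@](C)(O[Si](CC)(CC)CC)C[C@@H](OC(=O)C(C)=C)C(OC)OC | intermediate
14 | (2R,4R)‑6‑[3‑({[tert‑butyl(dimethyl)silyl]oxy}methyl)furan‑2‑yl]‑4‑methyl‑1,5‑dioxo‑4‑[(triethylsilyl)oxy]hexan‑2‑yl 2‑methylprop‑2‑enoate | CC(C)(C)[Si](C)(C)OCc1ccoc1CC(=O)[C@](C)(O[Si](CC)(CC)CC)C[C@@H](OC(=O)C(C)=C)C=O | intermediate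
15 | methyl prop‑2‑ynoate (methyl propiolate) | C#CC(=O)OC | starting material
16 | methyl 2‑[bis(2‑methylpropyl)alumanyl]prop‑2‑enoate | C=C(C(=O)OC)[Al](CC(C)C)CC(C)C | intermediate (not isolated)
17 | methyl (3RS,4R,6R)‑8‑[3‑({[tert‑butyl(dimethyl)silyl]oxy}methyl)furan‑2‑yl]‑3‑hydroxy‑6‑methyl‑2‑methylidene‑4‑[(2‑methylprop‑2‑enoyl)oxy]‑7‑oxo‑6‑[(triethylsilyl)oxy]octanoate | CC(C)(C)[Si](C)(C)OCc1ccoc1CC(=O)[C@](C)(O[Si](CC)(CC)CC)C[C@@H](OC(=O)C(C)=C)C(O)C(=C)C(=O)OC | intermediate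
18 | methyl (3RS,4R,6R)‑8‑[3‑({[tert‑butyl(dimethyl)silyl]oxy}methyl)furan‑2‑yl]‑3‑[(methanesulfonyl)oxy]‑6‑methyl‑2‑methylidene‑4‑[(2‑methylprop‑2‑enoyl)oxy]‑7‑oxo‑6‑[(triethylsilyl)oxy]octanoate | CC(C)(C)[Si](C)(C)OCc1ccoc1CC(=O)[C@](C)(O[Si](CC)(CC)CC)C[C@@H](OC(=O)C(C)=C)C(OS(C)(=O)=O)C(=C)C(=O)OC | intermediate (not isolated)
19 | methyl (2Z,4R,6R)‑2‑(bromomethyl)‑8‑[3‑({[tert‑butyl(dimethyl)silyl]oxy}methyl)furan‑2‑yl]‑6‑methyl‑4‑[(2‑methylprop‑2‑enoyl)oxy]‑7‑oxo‑6‑[(triethylsilyl)oxy]oct‑2‑enoate | CC(C)(C)[Si](C)(C)OCc1ccoc1CC(=O)[C@](C)(O[Si](CC)(CC)CC)C[C@@H](OC(=O)C(C)=C)/C=C(\CBr)C(=O)OC | intermediate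
20 | methyl (2Z,4R,6R)‑2‑(bromomethyl)‑6‑hydroxy‑8‑[3‑(hydroxymethyl)furan‑2‑yl]‑6‑methyl‑4‑[(2‑methylprop‑2‑enoyl)oxy]‑7‑oxooct‑2‑enoate | OCc1ccoc1CC(=O)[C@](C)(O)C[C@@H](OC(=O)C(C)=C)/C=C(\CBr)C(=O)OC | intermediate
21 | methyl (2Z,4R,6R,10Z)‑2‑(bromomethyl)‑6‑hydroxy‑10‑(hydroxymethyl)‑6‑methyl‑4‑[(2‑methylprop‑2‑enoyl)oxy]‑7,9,12‑trioxododeca‑2,10‑dienoate | O=C/C=C(/CO)C(=O)CC(=O)[C@](C)(O)C[C@@H](OC(=O)C(C)=C)/C=C(\CBr)C(=O)OC | intermediate (not isolated)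
22 | methyl (2Z,4R)‑2‑(bromomethyl)‑5‑{(2R,5RS)‑5‑hydroxy‑5‑[(2Z)‑1‑hydroxy‑4‑oxobut‑2‑en‑2‑yl]‑2‑methyl‑3‑oxooxolan‑2‑yl}‑4‑[(2‑methylprop‑2‑enoyl)oxy]pent‑2‑enoate | O=C/C=C(/CO)C1(O)CC(=O)[C@@](C)(C[C@@H](OC(=O)C(C)=C)/C=C(\CBr)C(=O)OC)O1 | intermediate (not isolated)
23 | methyl (2Z,4R)‑2‑(bromomethyl)‑5‑{(2R)‑5‑[(2Z)‑1‑hydroxy‑4‑oxobut‑2‑en‑2‑yl]‑2‑methyl‑3‑oxo‑2,3‑dihydrofuran‑2‑yl}‑4‑[(2‑methylprop‑2‑enoyl)oxy]pent‑2‑enoate | O=C/C=C(/CO)C1=CC(=O)[C@@](C)(C[C@@H](OC(=O)C(C)=C)/C=C(\CBr)C(=O)OC)O1 | intermediate (not isolated)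
24 | methyl (4Z,6R,7S,8R,10R)‑3,10‑epoxy‑6,15‑dihydroxy‑8‑[(2‑methylprop‑2‑enoyl)oxy]‑1‑oxogermacra‑2,4,11(13)‑trien‑12‑oate | C=C(C)C(=O)O[C@@H]1C[C@@]2(C)OC(=CC2=O)/C(CO)=C\[C@@H](O)[C@@H]1C(=C)C(=O)OC | intermediate (not isolated)
25 | (4Z,6R,7R,8R,10R)‑3,10‑epoxy‑15‑hydroxy‑8‑[(2‑methylprop‑2‑enoyl)oxy]‑1‑oxogermacra‑2,4,11(13)‑trien‑12,6‑olide | C=C(C)C(=O)O[C@@H]1C[C@@]2(C)OC(=CC2=O)/C(CO)=C\[C@H]2OC(=O)C(=C)[C@@H]21 | target

**Totals**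

Total step count: 13. Longest linear sequence: 10 steps (steps 1–3 then 7–13; the branch through steps 4–6 then 7–13 is equally long).

**Three steps most likely to fail**

Step 13 (one‑flask furan oxidation, cyclodehydration and ring closure). The cis‑keto‑enal may isomerise or condense before it is trapped, the 2 mM Barbier closure may oligomerise, and the C6/C7 facial selectivity is not certain. The fallback closes the ten‑membered ring first and forms the furanone across the ring; it sets out from 19 with both silyl ethers kept and comes back at 25. DMDO converts 19 into methyl (2Z,4R,6R,10Z)‑2‑(bromomethyl)‑10‑({[tert‑butyl(dimethyl)silyl]oxy}methyl)‑6‑methyl‑4‑[(2‑methylprop‑2‑enoyl)oxy]‑7,9,12‑trioxo‑6‑[(triethylsilyl)oxy]dodeca‑2,10‑dienoate F1. Indium in THF/aq. NH4Cl at high dilution closes C6–C7 to methyl (4Z,6R,7S,8R,10R)‑15‑{[tert‑butyl(dimethyl)silyl]oxy}‑6‑hydroxy‑8‑[(2‑methylprop‑2‑enoyl)oxy]‑1,3‑dioxo‑10‑[(triethylsilyl)oxy]germacra‑4,11(13)‑dien‑12‑oate F2, which lactonises to (4Z,6R,7R,8R,10R)‑15‑{[tert‑butyl(dimethyl)silyl]oxy}‑8‑[(2‑methylprop‑2‑enoyl)oxy]‑1,3‑dioxo‑10‑[(triethylsilyl)oxy]germacra‑4,11(13)‑dien‑12,6‑olide F3. HF·pyridine then removes both silyl groups to give (4Z,6R,7R,8R,10R)‑10,15‑dihydroxy‑8‑[(2‑methylprop‑2‑enoyl)oxy]‑1,3‑dioxogermacra‑4,11(13)‑dien‑12,6‑olide F4. Its 10‑hydroxyl adds across the ring to C3, giving (3R,4Z,6R,7R,8R,10R)‑3,10‑epoxy‑3,15‑dihydroxy‑8‑[(2‑methylprop‑2‑enoyl)oxy]‑1‑oxogermacra‑4,11(13)‑dien‑12,6‑olide F5, which loses water to 25.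

Step 7 (tin–lithium exchange and addition to the hindered α‑silyloxy lactone). The furfuryllithium may react at the ring, undergo silyl migration, or enolise the product. The fallback reverses the polarity at C2 so that the furan ring carbon is the nucleophile; it sets out from 10 and comes back at 12. Chloromethyllithium (ICH2Cl, MeLi·LiBr, THF, −78 °C) opens 10 to (3R,5R)‑1‑chloro‑5‑hydroxy‑6,6‑dimethoxy‑3‑methyl‑3‑[(triethylsilyl)oxy]hexan‑2‑one F6. Commercial furan‑3‑ylmethanol is silylated to tert‑butyl(furan‑3‑ylmethoxy)dimethylsilane F7, which is lithiated at C2 of the furan with n‑BuLi and transmetalated with ZnCl2 to chloro{3‑({[tert‑butyl(dimethyl)silyl]oxy}methyl)furan‑2‑yl}zinc F8. Negishi coupling of F8 with F6 (Pd(PPh3)4, THF, rt) gives 12.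

Step 10 (vinylalane addition to the α‑acyloxy aldehyde). C8 may epimerise, or the methacrylate may migrate to the new C7 hydroxyl. The fallback carries O8 as a silyl ether through the aldehyde stage and installs the methacrylate after the bromide; it sets out from 12 and comes back at 19. Excess Et3SiOTf/2,6‑lutidine then water silylates O8 and cleaves the acetal in one operation, giving (2R,4R)‑6‑[3‑({[tert‑butyl(dimethyl)silyl]oxy}methyl)furan‑2‑yl]‑4‑methyl‑5‑oxo‑2,4‑bis[(triethylsilyl)oxy]hexanal F9. Vinylalane 16 adds to give methyl (3RS,4R,6R)‑8‑[3‑({[tert‑butyl(dimethyl)silyl]oxy}methyl)furan‑2‑yl]‑3‑hydroxy‑6‑methyl‑2‑methylidene‑7‑oxo‑4,6‑bis[(triethylsilyl)oxy]octanoate F10. NBS/Me2S (CH2Cl2, 0 °C) effects the SN2′ bromination to methyl (2Z,4R,6R)‑2‑(bromomethyl)‑8‑[3‑({[tert‑butyl(dimethyl)silyl]oxy}methyl)furan‑2‑yl]‑6‑methyl‑7‑oxo‑4,6‑bis[(triethylsilyl)oxy]oct‑2‑enoate F11. PPTS in MeOH at 0 °C removes only the secondary triethylsilyl ether to give methyl (2Z,4R,6R)‑2‑(bromomethyl)‑8‑[3‑({[tert‑butyl(dimethyl)silyl]oxy}methyl)furan‑2‑yl]‑4‑hydroxy‑6‑methyl‑7‑oxo‑6‑[(triethylsilyl)oxy]oct‑2‑enoate F12. Acid‑catalysed acylation (methacrylic anhydride, Sc(OTf)3) then gives 19.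

**Further compounds**

F1 | step 13 | methyl (2Z,4R,6R,10Z)‑2‑(bromomethyl)‑10‑({[tert‑butyl(dimethyl)silyl]oxy}methyl)‑6‑methyl‑4‑[(2‑methylprop‑2‑enoyl)oxy]‑7,9,12‑trioxo‑6‑[(triethylsilyl)oxy]dodeca‑2,10‑dienoate | O=C/C=C(/CO[Si](C)(C)C(C)(C)C)C(=O)CC(=O)[C@](C)(O[Si](CC)(CC)CC)C[C@@H](OC(=O)C(C)=C)/C=C(\CBr)C(=O)OC
F2 | step 13 | methyl (4Z,6R,7S,8R,10R)‑15‑{[tert‑butyl(dimethyl)silyl]oxy}‑6‑hydroxy‑8‑[(2‑methylprop‑2‑enoyl)oxy]‑1,3‑dioxo‑10‑[(triethylsilyl)oxy]germacra‑4,11(13)‑dien‑12‑oate | C=C(C)C(=O)O[C@@H]1C[C@@](C)(O[Si](CC)(CC)CC)C(=O)CC(=O)/C(CO[Si](C)(C)C(C)(C)C)=C\[C@@H](O)[C@@H]1C(=C)C(=O)OC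
F3 | step 13 | (4Z,6R,7R,8R,10R)‑15‑{[tert‑butyl(dimethyl)silyl]oxy}‑8‑[(2‑methylprop‑2‑enoyl)oxy]‑1,3‑dioxo‑10‑[(triethylsilyl)oxy]germacra‑4,11(13)‑dien‑12,6‑olide | C=C(C)C(=O)O[C@@H]1C[C@@](C)(O[Si](CC)(CC)CC)C(=O)CC(=O)/C(CO[Si](C)(C)C(C)(C)C)=C\[C@H]2OC(=O)C(=C)[C@@H]21
F4 | step 13 | (4Z,6R,7R,8R,10R)‑10,15‑dihydroxy‑8‑[(2‑methylprop‑2‑enoyl)oxy]‑1,3‑dioxogermacra‑4,11(13)‑dien‑12,6‑olide | C=C(C)C(=O)O[C@@H]1C[C@@](C)(O)C(=O)CC(=O)/C(CO)=C\[C@H]2OC(=O)C(=C)[C@@H]21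
F5 | step 13 | (3R,4Z,6R,7R,8R,10R)‑3,10‑epoxy‑3,15‑dihydroxy‑8‑[(2‑methylprop‑2‑enoyl)oxy]‑1‑oxogermacra‑4,11(13)‑dien‑12,6‑olide | C=C(C)C(=O)O[C@@H]1C[C@@]2(C)O[C@](O)(CC2=O)/C(CO)=C\[C@H]2OC(=O)C(=C)[C@@H]21
F6 | step 7 | (3R,5R)‑1‑chloro‑5‑hydroxy‑6,6‑dimethoxy‑3‑methyl‑3‑[(triethylsilyl)oxy]hexan‑2‑one | ClCC(=O)[C@](C)(O[Si](CC)(CC)CC)C[C@@H](O)C(OC)OC
F7 | step 7 | tert‑butyl(furan‑3‑ylmethoxy)dimethylsilane | CC(C)(C)[Si](C)(C)OCc1ccoc1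
F8 | step 7 | chloro{3‑({[tert‑butyl(dimethyl)silyl]oxy}methyl)furan‑2‑yl}zinc | Cl[Zn]c1occc1CO[Si](C)(C)C(C)(C)C
F9 | step 10 | (2R,4R)‑6‑[3‑({[tert‑butyl(dimethyl)silyl]oxy}methyl)furan‑2‑yl]‑4‑methyl‑5‑oxo‑2,4‑bis[(triethylsilyl)oxy]hexanal | CC(C)(C)[Si](C)(C)OCc1ccoc1CC(=O)[C@](C)(O[Si](CC)(CC)CC)C[C@@H](O[Si](CC)(CC)CC)C=O
F10 | step 10 | methyl (3RS,4R,6R)‑8‑[3‑({[tert‑butyl(dimethyl)silyl]oxy}methyl)furan‑2‑yl]‑3‑hydroxy‑6‑methyl‑2‑methylidene‑7‑oxo‑4,6‑bis[(triethylsilyl)oxy]octanoate | CC(C)(C)[Si](C)(C)OCc1ccoc1CC(=O)[C@](C)(O[Si](CC)(CC)CC)C[C@@H](O[Si](CC)(CC)CC)C(O)C(=C)C(=O)OC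
F11 | step 10 | methyl (2Z,4R,6R)‑2‑(bromomethyl)‑8‑[3‑({[tert‑butyl(dimethyl)silyl]oxy}methyl)furan‑2‑yl]‑6‑methyl‑7‑oxo‑4,6‑bis[(triethylsilyl)oxy]oct‑2‑enoate | CC(C)(C)[Si](C)(C)OCc1ccoc1CC(=O)[C@](C)(O[Si](CC)(CC)CC)C[C@@H](O[Si](CC)(CC)CC)/C=C(\CBr)C(=O)OC
F12 | step 10 | methyl (2Z,4R,6R)‑2‑(bromomethyl)‑8‑[3‑({[tert‑butyl(dimethyl)silyl]oxy}methyl)furan‑2‑yl]‑4‑hydroxy‑6‑methyl‑7‑oxo‑6‑[(triethylsilyl)oxy]oct‑2‑enoate | CC(C)(C)[Si](C)(C)OCc1ccoc1CC(=O)[C@](C)(O[Si](CC)(CC)CC)C[C@@H](O)/C=C(\CBr)C(=O)OC
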